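**Retrosynthetic overview**
- Target ⇐ anti-bis-epoxide diacetate: water opens only the 4,5-oxirane, at its outer carbon C4 with inversion, and the 1,6-oxirane survives.
- Bis-epoxide ⇐ trans-diol of the cyclohexa-1,3-dienylmethyl benzoate: both oxiranes are made in one flask by a twofold hydroxyl-directed epoxidation (the two OH groups are trans, so the oxiranes come out anti, each cis to its own carbinol).
- Diene-diol ⇐ acetoxy-hydroxy dienal (reduction, benzoylation) ⇐ epoxy α-bromo aldehyde by loss of HBr and vinylogous oxirane opening.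
- Epoxy bromo aldehyde ⇐ catalytic enantioselective Diels–Alder adduct of 1-acetoxybutadiene and 2-bromoacrolein (only source of absolute configuration).
- Ring order: carbocycle → auxiliary 3,4-oxirane (made, then opened to set C3–O) → 1,6- and 4,5-oxiranes together → 4,5-oxirane opened.

Convention and assumption: in every intermediate the ring carbons carry the target's locants (C1 = oxirane carbon bearing CH2O, C2/C3 = acetoxy carbons, C4/C5 = carbinol carbons, C6 = oxirane CH); 2-bromoacrolein is taken as a purchasable reagent.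

**Step 1**
Reactants: 1 (1E)-buta-1,3-dien-1-yl acetate; 2 2-bromoprop-2-enal
Product: 3 (1R,6R)-6-bromo-6-formylcyclohex-2-en-1-yl acetate
Conditions: oxazaborolidinone from N-tosyl-(S)-tryptophan and BuB(OH)2 (10 mol %), 1 (2 equiv, commercial E/Z mixture), CH2Cl2, −78 °C; chromatography
Reagents that add atoms: none
Why: Corey–Loh catalytic enantioselective Diels–Alder reaction; "ortho" regiochemistry puts the acetoxy carbon next to the bromo-formyl carbon, the catalyst blocks one face of the s-cis-bound 2-bromoacrolein and is expected to set the bromo carbon as R (as it does with isoprene and cyclopentadiene), and endo-formyl addition sets the acetoxy carbon (C2) as R; the minor exo-formyl diastereomer is removed here because it would erode the ee once the bromo carbon becomes trigonal.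

**Step 2**
Reactants: 3 (1R,6R)-6-bromo-6-formylcyclohex-2-en-1-yl acetate
Product: 4 (1S,2R,3R,6S)-3-bromo-3-formyl-7-oxabicyclo[4.1.0]heptan-2-yl acetate
Conditions: dimethyldioxirane (1.2 equiv), acetone, 0 °C
Reagents that add atoms: dimethyldioxirane, CC1(C)OO1
Why: Dioxirane epoxidation of the only alkene, anti to the allylic acetoxy group and to the cis formyl group, so the new C3–O bond is trans to C2–OAc; the aldehyde is oxidised far more slowly than the alkene.

**Step 3**
Reactants: 4 (1S,2R,3R,6S)-3-bromo-3-formyl-7-oxabicyclo[4.1.0]heptan-2-yl acetate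
Product: 6 (1S,6S)-2-formyl-6-hydroxycyclohexa-2,4-dien-1-yl acetate, via epoxy enal 5 (not isolated)
Conditions: DBU (2.2 equiv), CH2Cl2, −40 → 0 °C; pH 7 buffer quench
Reagents that add atoms: none
Why: E2 dehydrobromination (axial Br, axial H on C6) gives enal 5, then γ-deprotonation at C5 and vinylogous E1cB opening of the oxirane at C4 gives the conjugated dienal; the C3–O bond is not touched, so the trans C2/C3 relationship from step 2 is kept.

**Step 4**
Reactants: 6 (1S,6S)-2-formyl-6-hydroxycyclohexa-2,4-dien-1-yl acetate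
Product: 7 (1S,2S)-3-(hydroxymethyl)cyclohexa-3,5-diene-1,2-diol
Conditions: iBu2AlH (4.5 equiv), CH2Cl2, −78 → 0 °C; aq. KNaC4H4O6 work-up
Reagents that add atoms: none
Why: 1,2-hydride reduction of the dienal and reductive cleavage of the acetate by iBu2AlH; no stereocentre is involved, and any acetyl-migration isomer of 6 converges on the same triol.

**Step 5**
Reactants: 7 (1S,2S)-3-(hydroxymethyl)cyclohexa-3,5-diene-1,2-diol
Product: 8 [(5S,6S)-5,6-dihydroxycyclohexa-1,3-dien-1-yl]methyl benzoate
Conditions: BzCl (1.05 equiv), 2,4,6-collidine, CH2Cl2, −78 → −30 °C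
Reagents that add atoms: benzoyl chloride, O=C(Cl)c1ccccc1
Why: Chemoselective O-acylation of the unhindered primary allylic alcohol over the two secondary alcohols at low temperature with a hindered base.

**Step 6 (key step)**
Reactants: 8 [(5S,6S)-5,6-dihydroxycyclohexa-1,3-dien-1-yl]methyl benzoate
Product: 10 [(1R,2S,4R,5R,6R,7R)-5,6-dihydroxy-3,8-dioxatricyclo[5.1.0.0(2,4)]octan-4-yl]methyl benzoate, via mono-epoxide diol 9 (not isolated)
Conditions: VO(acac)2 (5 mol %), tBuOOH (2.5 equiv, decane), CH2Cl2, 0 °C → rt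
Reagents that add atoms: tert-butyl hydroperoxide, CC(C)(C)OO
Why: Twofold Sharpless–Michaelson hydroxyl-directed epoxidation in one flask: C2–OH delivers oxygen to the C1=C6 alkene on its own face and C3–OH does the same for C4=C5 on the opposite face, and the second epoxidation is also anti to the first oxirane, so all three controls agree and C1, C6, C4 and C5 are set together as the anti-bis-epoxide.

**Step 7**
Reactants: 10 [(1R,2S,4R,5R,6R,7R)-5,6-dihydroxy-3,8-dioxatricyclo[5.1.0.0(2,4)]octan-4-yl]methyl benzoate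
Product: 11 [(1R,2S,4S,5R,6S,7S)-5,6-bis(acetyloxy)-3,8-dioxatricyclo[5.1.0.0(2,4)]octan-4-yl]methyl benzoate
Conditions: Ac2O (3 equiv), pyridine, DMAP (cat.), CH2Cl2, 0 °C → rt
Reagents that add atoms: acetic anhydride, CC(=O)OC(C)=O
Why: DMAP-catalysed acetylation of both secondary alcohols; the oxiranes are inert to these conditions and no stereocentre is touched.

**Step 8**
Reactants: 11 [(1R,2S,4S,5R,6S,7S)-5,6-bis(acetyloxy)-3,8-dioxatricyclo[5.1.0.0(2,4)]octan-4-yl]methyl benzoate
Product: 12 [(1S,2R,3S,4R,5R,6S)-2,3-bis(acetyloxy)-4,5-dihydroxy-7-oxabicyclo[4.1.0]heptan-1-yl]methyl benzoate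
Conditions: Sc(OTf)3 (5 mol %), H2O (10 equiv), MeCN, 0 °C → rt; stopped when 11 is consumed
Reagents that add atoms: water, O
Why: Lewis-acid-catalysed SN2-type trans-opening of an oxirane by water at C4 with inversion: C4 is the outer carbon of the anti-diepoxide array, whereas C5 and C6 are each flanked by the other oxirane (attack there would come in syn to the neighbouring oxirane oxygen) and C1 is quaternary, and Sc bound between the C3 acetate carbonyl and the cis 4,5-oxirane oxygen polarises the C4–O bond; this gives 4-OH trans to both 3-OAc and 5-OH with the 1,6-oxirane intact.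

**Compound list**
1 | (1E)-buta-1,3-dien-1-yl acetate | CC(=O)O/C=C/C=C | starting material
2 | 2-bromoprop-2-enal (2-bromoacrolein) | C=C(Br)C=O | starting material
3 | (1R,6R)-6-bromo-6-formylcyclohex-2-en-1-yl acetate | O=C[C@@]1(Br)CCC=C[C@H]1OC(C)=O | intermediate
4 | (1S,2R,3R,6S)-3-bromo-3-formyl-7-oxabicyclo[4.1.0]heptan-2-yl acetate | O=C[C@@]1(Br)CC[C@@H]2O[C@@H]2[C@H]1OC(C)=O | intermediate
5 | (1S,2S,6S)-3-formyl-7-oxabicyclo[4.1.0]hept-3-en-2-yl acetate | O=CC1=CC[C@@H]2O[C@@H]2[C@H]1OC(C)=O | intermediate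
6 | (1S,6S)-2-formyl-6-hydroxycyclohexa-2,4-dien-1-yl acetate | O[C@H]1C=CC=C(C=O)[C@@H]1OC(C)=O | intermediate
7 | (1S,2S)-3-(hydroxymethyl)cyclohexa-3,5-diene-1,2-diol | O[C@H]1C=CC=C(CO)[C@@H]1O | intermediate
8 | [(5S,6S)-5,6-dihydroxycyclohexa-1,3-dien-1-yl]methyl benzoate | O[C@H]1C=CC=C(COC(=O)c2ccccc2)[C@@H]1O | intermediate
9 | [(1R,2R,3S,6S)-2,3-dihydroxy-7-oxabicyclo[4.1.0]hept-4-en-1-yl]methyl benzoate | O[C@H]1C=C[C@@H]2O[C@]2(COC(=O)c2ccccc2)[C@@H]1O | intermediate
10 | [(1R,2S,4R,5R,6R,7R)-5,6-dihydroxy-3,8-dioxatricyclo[5.1.0.0(2,4)]octan-4-yl]methyl benzoate | O[C@H]1[C@H]3O[C@H]3[C@@H]2O[C@]2(COC(=O)c2ccccc2)[C@@H]1O | intermediate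
11 | [(1R,2S,4S,5R,6S,7S)-5,6-bis(acetyloxy)-3,8-dioxatricyclo[5.1.0.0(2,4)]octan-4-yl]methyl benzoate | CC(=O)O[C@H]1[C@H]3O[C@H]3[C@@H]2O[C@]2(COC(=O)c2ccccc2)[C@@H]1OC(C)=O | intermediate
12 | [(1S,2R,3S,4R,5R,6S)-2,3-bis(acetyloxy)-4,5-dihydroxy-7-oxabicyclo[4.1.0]heptan-1-yl]methyl benzoate | CC(=O)O[C@H]1[C@H](O)[C@@H](O)[C@@H]2O[C@]2(COC(=O)c2ccccc2)[C@@H]1OC(C)=O | target

**Totals**
Total step count: 8. Longest linear sequence: 8 (fully linear).

**Three steps most likely to fail**

1. Step 8 (which oxirane carbon water attacks). The opening at C4 runs against the usual preference of a 3-acyloxy cyclohexene oxide for attack at the carbon remote from the acyloxy group, and it must pass through the ring conformer with axial acetoxy groups. Attack at C5, or benzoate participation at C1, would give isomers. Fallback, setting out from 11 and returning at 12: replace the metal-catalysed hydration by carboxylic acidolysis and transesterification. Formic acid (HCO2H, CH2Cl2, 0 °C) opens the 4,5-oxirane as an unhindered carboxylic-acid nucleophile at the sterically open outer carbon and gives [(1S,2R,3S,4R,5R,6S)-2,3-bis(acetyloxy)-4-(formyloxy)-5-hydroxy-7-oxabicyclo[4.1.0]heptan-1-yl]methyl benzoate F1. Formyl migration between O4 and O5 does not matter. KHCO3 in MeOH at 0 °C then removes the formyl group in the presence of the acetates and the benzoate and gives 12.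

2. Step 3 (the base cascade). The dienal 6 can aromatise by loss of acetic acid, and the bromo aldehyde can eliminate toward C2. Fallback, setting out from 3 and returning at 6: introduce the C3 oxygen and the C4=C5 double bond by an ene reaction, not by epoxide opening. A Schenck ene reaction (O2, tetraphenylporphyrin, visible light, CH2Cl2, 0 °C) adds singlet oxygen to C3 anti to the acetoxy group, takes the allylic hydrogen from C5 and shifts the alkene, giving (1R,2S,6R)-6-bromo-6-formyl-2-hydroperoxycyclohex-3-en-1-yl acetate F2. PPh3 reduces it to (1R,2S,6R)-6-bromo-6-formyl-2-hydroxycyclohex-3-en-1-yl acetate F3. DBU (1.1 equiv, −20 °C) then only has to perform the E2 loss of HBr, which gives 6.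

3. Step 2 (face selectivity of the epoxidation). Allylic acetates steer dioxiranes only moderately, and the cis-epoxide would lead to the cis-diol series. Fallback, setting out from 3 and returning at 7: set the C3 oxygen by osmylation. OsO4 (cat.) with N-methylmorpholine N-oxide in acetone–water dihydroxylates anti to the allylic acetoxy group and gives (1R,2S,3S,6R)-6-bromo-6-formyl-2,3-dihydroxycyclohexyl acetate F4. Ac2O, pyridine and DMAP give (1S,2S,3R,4R)-4-bromo-4-formylcyclohexane-1,2,3-triyl triacetate F5. DBU removes HBr and then, by vinylogous E1cB, the C4 acetate, giving (1S,2S)-3-formylcyclohexa-3,5-diene-1,2-diyl diacetate F6. iBu2AlH (6 equiv) reduces the aldehyde and cleaves both acetates to give 7.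

**Further compounds**
F1 | step 8 | [(1S,2R,3S,4R,5R,6S)-2,3-bis(acetyloxy)-4-(formyloxy)-5-hydroxy-7-oxabicyclo[4.1.0]heptan-1-yl]methyl benzoate | CC(=O)O[C@H]1[C@H](OC=O)[C@@H](O)[C@@H]2O[C@]2(COC(=O)c2ccccc2)[C@@H]1OC(C)=O
F2 | step 3 | (1R,2S,6R)-6-bromo-6-formyl-2-hydroperoxycyclohex-3-en-1-yl acetate | O=C[C@@]1(Br)CC=C[C@H](OO)[C@H]1OC(C)=O
F3 | step 3 | (1R,2S,6R)-6-bromo-6-formyl-2-hydroxycyclohex-3-en-1-yl acetate | O=C[C@@]1(Br)CC=C[C@H](O)[C@H]1OC(C)=O
F4 | step 2 | (1R,2S,3S,6R)-6-bromo-6-formyl-2,3-dihydroxycyclohexyl acetate | O=C[C@@]1(Br)CC[C@H](O)[C@H](O)[C@H]1OC(C)=O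
F5 | step 2 | (1S,2S,3R,4R)-4-bromo-4-formylcyclohexane-1,2,3-triyl triacetate | O=C[C@@]1(Br)CC[C@H](OC(C)=O)[C@H](OC(C)=O)[C@H]1OC(C)=O
F6 | step 2 | (1S,2S)-3-formylcyclohexa-3,5-diene-1,2-diyl diacetate | CC(=O)O[C@H]1C=CC=C(C=O)[C@@H]1OC(C)=O
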